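(Readings and results stem from a simulated flask for substances that don't exist, noise included.)

Begin with an easy count. If one nucleophile couples with one electrophile, the nucleophile charged covers 90.0% of the electrophile charged. I call this share the ceiling and carry it through, and it makes the nucleophile the limiting reagent.

the same everywhere: electrophile 0.20 M
- cedar: nucleophile 0.18 M; free base 0.60 M; the very flask that is asked about, followed so far
- flask: nucleophile 0.180 M; free base 0.600 M; time 12 h

cedar run (percent of the electrophile charged)

| time / h | electrophile / % | target / % |
|---|---|---|
| 0.417 | 23.7 | 70.3 |
| 0.833 | 19.1 | 79.4 |
| 2.00 | 13.9 | 80.7 |
| 5.00 | 11.4 | 78.8 |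

(readings scatter by 1 percentage point)

* part of the electrophile that has reacted at 12 h
* share of the unused nucleophile that is free and not bound as protonated nucleophile, at 12 h

Now take the rate, as a share of the electrophile charged per hour. In the cedar run, which is this same flask followed so far, electrophile goes at 1.83 h⁻¹ on average up to the first reading. Between the last two readings it goes at 0.00833 h⁻¹, about 220 times slower.

If the rate goes with electrophile left times nucleophile left, two factors slow it. Between those two spans the electrophile present, taken as the mean of each span's ends, falls by a factor of 4.89 as read. The other factor, the nucleophile that can still react, whether used up or bound, must then give the rest, roughly 44.9 as read. That factor is larger, so I expect the rate to fade with the nucleophile, and my reckoning for 12 h is the ceiling itself, 90.0% reacted. The runs do not show how much nucleophile is bound, so for that share I have a guess and no reckoning.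

The forecast, higher than my ceiling, gives 91% reacted (88.5% to 94.5%) on the suspicion of “a slow side loss of electrophile or target”, and 30% free (10% to 60%).

The flask gives 88.5% reacted and 97.6% of the unused nucleophile free at 12 h.

    electrophile + nucleophile → acid set free + target (k = 47.0 M⁻¹ h⁻¹)
    nucleophile + acid set free ⇌ protonated nucleophile, settled at all times (K = 60.0 M⁻¹)
    acid set free + free base ⇌ salt of the base, settled at all times (K = 1000 M⁻¹)
    nucleophile + target → over-reaction product (k = 0.560 M⁻¹ h⁻¹)
    target ⇌ isomer of the product (K = 0.110, k = 0.0580 h⁻¹)

Its over-reaction product stands at 1.47% of the electrophile charged, and the ceiling less the answer is 1.5 percentage points, the same size. Now put the ceiling to a neighbour charged with 0.12 M of electrophile, other charges as here. There the same nucleophile comes to 150% of the electrophile, above the whole charge, and that neighbour ends with 100% reacted and 17.5% of its nucleophile left.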